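At 80 min I want the contents of the flask. It has the charges of starting material and second substrate of Saturday's run, but 1.34 times its free enzyme.

the same everywhere: starting material 20 mM
- Monday's: second substrate 12 mM; free enzyme 0.41 µM; run made earlier
- Saturday's: second substrate 12 mM; free enzyme 0.61 µM; run made earlier
- flask: second substrate 12.0 mM; free enzyme 0.82 µM; time 80 min

| run | time / min | starting material / % | target / % |
|---|---|---|---|
| Monday's | 8.00 | 72.3 | 19.4 |
| Monday's | 12.0 | 60.9 | 22.9 |
| Monday's | 20.0 | 41.5 | 27.3 |
| Monday's | 25.0 | 32.8 | 29.6 |
| Monday's | 40.0 | 20.3 | 30.1 |
| Monday's | 60.0 | 12.1 | 28.3 |
| Monday's | 90.0 | 7.2 | 25.9 |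
| Saturday's | 5.00 | 75.7 | 19.7 |
| Saturday's | 15.0 | 42.2 | 33.2 |
| Saturday's | 25.0 | 24.1 | 36.1 |
| Saturday's | 40.0 | 16.0 | 33.3 |
| Saturday's | 60.0 | 10.1 | 28.9 |
| Saturday's | 80.0 | 6.9 | 28.0 |
| Saturday's | 90.0 | 5.3 | 26.0 |

(standard deviation of a reading: 1 percentage point)

1. the starting material in the flask at 80 min, as a percentage of the starting material charged
2. the target in the flask at 80 min, as a percentage of the starting material charged

- percent here means starting material units held: one side product counts as two
- on the list of suspects stand: starting material + free enzyme <-> first complex; first complex <-> loaded enzyme + first product; second substrate + loaded enzyme <-> second complex; second complex -> free enzyme + target; starting material + target -> side product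

Each target made uses one second substrate. Each side product takes one target and one starting material, and it counts two in the percentages. I combine these two balances. With the charges here, they give 20.0 %: the end gap, which is target minus starting material after c(second substrate) has reached zero, reckoned as twice the charge of second substrate, less the charge of starting material, over the charge of starting material. The enzyme charge does not enter it, and the side step takes one of each, so from that point on the difference stays put.

Enzyme shows in how soon a run gets there. At 40.0 min, the difference in Monday's run reads 9.8 percentage points, smaller than the 17 points of Saturday's run. At 90.0 min, they read 19 points and 21 points. I take Saturday's reading of 6.9 % starting material at 80.0 min for the flask, and the gap then gives 26.9 % target.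

The forecast says 6.7 % starting material and 26.9 % target, holding of second substrate that “the enzyme stops when that runs out”. Its starting material is lower than mine.

The flask gives 7.25 % starting material and 27.2 % target.

    starting material + free enzyme ⇌ first complex (K = 44.0 L mol⁻¹, k = 5.51 × 10⁵ L mol⁻¹ s⁻¹)
    first complex ⇌ loaded enzyme + first product (K = 0.0199 M, k = 8370 min⁻¹)
    second substrate + loaded enzyme ⇌ second complex (K = 150 L mol⁻¹, k = 1.47 × 10⁵ L mol⁻¹ s⁻¹)
    second complex → free enzyme + target (k = 4610 min⁻¹)
    starting material + target → side product (k = 2.92 L mol⁻¹ min⁻¹)

In the flask at 80.0 min, second substrate, the limiting reagent, stands at 0.0707 % of its charge, and target minus starting material is 19.9 %, against the end gap of 20.0 %. The flask is not at rest: 7.25 % starting material stands beside 27.2 % target. A neighbouring flask with 34 mM starting material has a gap of −29.4 %, and it holds 31.4 % starting material and 1.96 % target, a difference of −29.4 %. Left until 800 min, the flask holds 0 % starting material and 20.0 % target.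

(The earlier runs and the new flask were generated by integration for substances that don't exist; the scatter is artificial.)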